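**Retrosynthetic overview**
1. Target 22 ⇐ triyne 21: one global Lindlar semi-hydrogenation turns C5≡C6, C14≡C15 and C17≡C18 into the three Z alkenes.
2. 21 ⇐ ynal 17 + ester homoenolate 19 (from iodoester 18): the C3–C4 bond is made last, by catalyst-controlled addition of a β-metallated ester to the aldehyde, which creates C4 (R) and the 1,4-dioxygen pattern of the side chain.
3. 17 ⇐ hydroxy-enone 12 + ynal acetal 3 (C7=C8 by aldol condensation); 3 ⇐ 1 by formylation.
4. 12 ⇐ (S)-4-silyloxycyclopentenone 4 + propargyl bromide 5 + 1-bromopent-2-yne 8; C12 is set by addition anti to the OTBS group, and the directing carbinol is then oxidised to the C9 ketone.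
5. Rings: the only ring, the cyclopentenone, is bought with 4; no ring is formed or opened.

Assumption: 4 is purchased as the single (S) enantiomer; positions are given in prostanoid numbering (C1 ester carbon to C20 methyl).

Step 1
Reactants: 1 3,3-diethoxyprop-1-yne
Product: 3 4,4-diethoxybut-2-ynal, via lithium acetylide 2 (not isolated)
Conditions: n-BuLi, THF, −78 °C; DMF, −78 → 0 °C; poured into cold aq. KH2PO4
Reagents that add atoms: N,N-dimethylformamide, CN(C)C=O
Why: formylation of a lithium acetylide with DMF, where the buffered inverse quench keeps the liberated Me2NH from adding to the ynal; no stereocentre is involved.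

Step 2
Reactants: 4 (S)-4-[(tert-butyldimethylsilyl)oxy]cyclopent-2-en-1-one; 5 3-bromoprop-1-yne (propargyl bromide)
Product: 7 (1R,4S)-4-[(tert-butyldimethylsilyl)oxy]-1-(prop-2-yn-1-yl)cyclopent-2-en-1-ol, via allenylmagnesium bromide 6 (not isolated)
Conditions: 5, Mg, ZnBr2 (2 mol %), Et2O, 0 °C; then 4, Et2O, −78 °C; aq. NH4Cl
Reagents that add atoms: none
Why: Grignard 1,2-addition with allenyl-to-propargyl transposition, entering the carbonyl face anti to the silyloxy group so that the new tertiary carbinol (future C12) is R and cis-1,4 to OTBS, the minor epimer being removed by chromatography.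

Step 3
Reactants: 7 (1R,4S)-4-[(tert-butyldimethylsilyl)oxy]-1-(prop-2-yn-1-yl)cyclopent-2-en-1-ol; 8 1-bromopent-2-yne
Product: 10 (1R,4S)-4-[(tert-butyldimethylsilyl)oxy]-1-(octa-2,5-diyn-1-yl)cyclopent-2-en-1-ol, via copper acetylide 9 (not isolated)
Conditions: CuI (1.0 equiv), Cs2CO3 (1.5 equiv), DMF, 23 °C
Reagents that add atoms: none
Why: copper-mediated propargylation of a terminal alkyne (alkynylcopper displacement of a propargylic bromide) gives the skipped diyne under carbonate conditions that leave the tertiary alcohol, the silyl ether and both stereocentres untouched.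

Step 4
Reactants: 10 (1R,4S)-4-[(tert-butyldimethylsilyl)oxy]-1-(octa-2,5-diyn-1-yl)cyclopent-2-en-1-ol
Product: 11 (1R,4S)-1-(octa-2,5-diyn-1-yl)cyclopent-2-ene-1,4-diol
Conditions: n-Bu4NF (1.2 equiv), THF, 0 °C
Reagents that add atoms: none
Why: fluoride-induced desilylation frees the secondary allylic alcohol, and the short exposure at 0 °C avoids base isomerisation of the skipped diyne.

Step 5
Reactants: 11 (1R,4S)-1-(octa-2,5-diyn-1-yl)cyclopent-2-ene-1,4-diol
Product: 12 (R)-4-hydroxy-4-(octa-2,5-diyn-1-yl)cyclopent-2-en-1-one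
Conditions: MnO2 (activated, 15 equiv), CH2Cl2, 23 °C
Reagents that add atoms: none
Why: chemoselective MnO2 oxidation of an allylic alcohol, in which only the secondary carbinol (its directing role finished) can be oxidised while the tertiary C12 carbinol stays R.

Step 6
Reactants: 12 (R)-4-hydroxy-4-(octa-2,5-diyn-1-yl)cyclopent-2-en-1-one; 3 4,4-diethoxybut-2-ynal
Product: 16 (1S,5E)-5-(4,4-diethoxybut-2-yn-1-ylidene)-1-(octa-2,5-diyn-1-yl)-4-oxocyclopent-2-en-1-yl acetate, via dilithium alkoxide enolate 13 (not isolated), via dilithium aldolate 14 (not isolated), via aldol diacetate 15 (not isolated)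
Conditions: 12 added to LiN(iPr)2 (2.1 equiv), THF, −78 °C; 3, −78 °C; Ac2O (5 equiv), −78 → 0 °C; Et3N, DMAP (0.2 equiv), 0 → 23 °C
Reagents that add atoms: acetic anhydride, CC(=O)OC(C)=O
Why: aldol condensation (kinetic α'-enolate addition to the aldehyde, acetylation, then E1cB loss of the secondary β-acetate), in which the C12 alkoxide can neither eliminate nor undergo retro-aldol once C8 is an enolate carbon, elimination runs toward the conjugated enyne and not toward a cyclopentadienone, the thermodynamically preferred 7E alkene forms, and C12 is unchanged in space (its descriptor becomes S only through the priority change at C8).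

Step 7
Reactants: 16 (1S,5E)-5-(4,4-diethoxybut-2-yn-1-ylidene)-1-(octa-2,5-diyn-1-yl)-4-oxocyclopent-2-en-1-yl acetate
Product: 17 (1S,5E)-1-(octa-2,5-diyn-1-yl)-4-oxo-5-(4-oxobut-2-yn-1-ylidene)cyclopent-2-en-1-yl acetate
Conditions: TFA/H2O (1:1), CHCl3, 0 °C
Reagents that add atoms: water, O
Why: acid-catalysed acetal hydrolysis, which the tertiary acetate survives because its ionisation would give a destabilised cyclopentadienone-type cation; C12 and the 7E alkene are untouched.

Step 8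
Reactants: 17 (1S,5E)-1-(octa-2,5-diyn-1-yl)-4-oxo-5-(4-oxobut-2-yn-1-ylidene)cyclopent-2-en-1-yl acetate; 18 methyl 3-iodopropanoate
Product: 21 methyl (4R,7E)-4-(acetyloxy)-7-[(2S)-2-(acetyloxy)-2-(octa-2,5-diyn-1-yl)-5-oxocyclopent-3-en-1-ylidene]hept-5-ynoate, via bis(3-methoxy-3-oxopropyl)zinc 19 (not isolated), via zinc alkoxide 20 (not isolated)
Conditions: 18, Et2Zn, CuI (0.3 mol %), neat, 50 °C, then vacuum; Ti(OiPr)4 (2 equiv), (1S,2S)-1,2-bis(trifluoromethanesulfonamido)cyclohexane (8 mol %), toluene, −20 °C; 17; Ac2O (excess), −20 → 0 °C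
Reagents that add atoms: acetic anhydride, CC(=O)OC(C)=O
Why: Proposed new method: a catalytic enantioselective homoenolate addition to an aldehyde, in which the β-zincio ester 19 (an ester homoenolate, d3 reagent) is transferred to the chiral titanium bis(sulfonamide) complex and attacks the Re face of the ynal carbonyl of 17, so that C3 and C4, both electrophilic in conventional acrylate/aldehyde terms, are joined and C4 is created as R in one catalyst-controlled operation (the (1R,2R)-ligand gives the opposite, S, sense with unsaturated aldehydes); the closest known reactions are the Ti(OiPr)4/bis(triflamide)-catalysed enantioselective addition of functionalised dialkylzincs to ynals and the Lewis-acid-promoted addition of zinc and titanium ester homoenolates to aldehydes, such alkylzinc/alkyltitanium species do not attack ketones, enones, esters or acetates at −20 °C, and acetylating alkoxide 20 in the flask prevents γ-lactonisation.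

Step 9
Reactants: 21 methyl (4R,7E)-4-(acetyloxy)-7-[(2S)-2-(acetyloxy)-2-(octa-2,5-diyn-1-yl)-5-oxocyclopent-3-en-1-ylidene]hept-5-ynoate
Product: 22 methyl (4R,5Z,7E)-4-(acetyloxy)-7-[(2S)-2-(acetyloxy)-2-[(2Z,5Z)-octa-2,5-dien-1-yl]-5-oxocyclopent-3-en-1-ylidene]hept-5-enoate (the target, 17,18-dehydroclavulone of the question)
Conditions: H2 (1 atm), Pd/CaCO3 poisoned with Pb(OAc)2 (Lindlar catalyst), quinoline, EtOAc, 0 °C, dark, stopped after 3 equiv H2
Reagents that add atoms: none
Why: Lindlar semi-hydrogenation, in which syn delivery of H2 on the poisoned palladium surface gives the 5Z, 14Z and 17Z alkenes in one operation while quinoline suppresses reduction of the enone and the new diene; C4, C12 and the 7E alkene are not touched.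

**Compound list**
1 | 3,3-diethoxyprop-1-yne | C#CC(OCC)OCC | starting material
2 | lithium 3,3-diethoxyprop-1-yn-1-ide | [Li+].[C-]#CC(OCC)OCC | intermediate
3 | 4,4-diethoxybut-2-ynal | O=CC#CC(OCC)OCC | intermediate
4 | (S)-4-[(tert-butyldimethylsilyl)oxy]cyclopent-2-en-1-one | O=C1C=C[C@@H](O[Si](C)(C)C(C)(C)C)C1 | starting material
5 | 3-bromoprop-1-yne (propargyl bromide) | C#CCBr | starting material
6 | allenylmagnesium bromide (propa-1,2-dien-1-ylmagnesium bromide) | C=C=C[Mg]Br | intermediate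
7 | (1R,4S)-4-[(tert-butyldimethylsilyl)oxy]-1-(prop-2-yn-1-yl)cyclopent-2-en-1-ol (OH and OTBS cis) | C#CC[C@]1(O)C=C[C@@H](O[Si](C)(C)C(C)(C)C)C1 | intermediate
8 | 1-bromopent-2-yne | CCC#CCBr | starting material
9 | copper acetylide of 7 (monovalent copper on the terminal alkyne carbon) | [Cu]C#CC[C@]1(O)C=C[C@@H](O[Si](C)(C)C(C)(C)C)C1 | intermediate
10 | (1R,4S)-4-[(tert-butyldimethylsilyl)oxy]-1-(octa-2,5-diyn-1-yl)cyclopent-2-en-1-ol | CCC#CCC#CC[C@]1(O)C=C[C@@H](O[Si](C)(C)C(C)(C)C)C1 | intermediate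
11 | (1R,4S)-1-(octa-2,5-diyn-1-yl)cyclopent-2-ene-1,4-diol (cis diol) | CCC#CCC#CC[C@]1(O)C=C[C@@H](O)C1 | intermediate
12 | (R)-4-hydroxy-4-(octa-2,5-diyn-1-yl)cyclopent-2-en-1-one | CCC#CCC#CC[C@]1(O)C=CC(=O)C1 | intermediate
13 | dilithium (S)-1-(octa-2,5-diyn-1-yl)cyclopenta-2,4-diene-1,4-bis(olate) (C12 alkoxide plus C8=C9 enolate of 12) | CCC#CCC#CC[C@]1([O-])C=CC([O-])=C1.[Li+].[Li+] | intermediate
14 | dilithium dialkoxide of (4S)-5-(4,4-diethoxy-1-hydroxybut-2-yn-1-yl)-4-hydroxy-4-(octa-2,5-diyn-1-yl)cyclopent-2-en-1-one (epimers at ring C5 and the side-chain carbinol) | CCC#CCC#CC[C@]1([O-])C=CC(=O)C1C([O-])C#CC(OCC)OCC.[Li+].[Li+] | intermediate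
15 | (1S)-5-[1-(acetyloxy)-4,4-diethoxybut-2-yn-1-yl]-1-(octa-2,5-diyn-1-yl)-4-oxocyclopent-2-en-1-yl acetate (epimers at ring C5 and the side-chain carbinol) | CCC#CCC#CC[C@]1(OC(C)=O)C=CC(=O)C1C(OC(C)=O)C#CC(OCC)OCC | intermediate
16 | (1S,5E)-5-(4,4-diethoxybut-2-yn-1-ylidene)-1-(octa-2,5-diyn-1-yl)-4-oxocyclopent-2-en-1-yl acetate | CCC#CCC#CC[C@]1(OC(C)=O)C=CC(=O)/C1=C/C#CC(OCC)OCC | intermediate
17 | (1S,5E)-1-(octa-2,5-diyn-1-yl)-4-oxo-5-(4-oxobut-2-yn-1-ylidene)cyclopent-2-en-1-yl acetate | CCC#CCC#CC[C@]1(OC(C)=O)C=CC(=O)/C1=C/C#CC=O | intermediate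
18 | methyl 3-iodopropanoate | COC(=O)CCI | starting material
19 | bis(3-methoxy-3-oxopropyl)zinc | COC(=O)CC[Zn]CCC(=O)OC | intermediate
20 | (3-methoxy-3-oxopropyl)zinc alkoxide of methyl (4R,7E)-7-[(2S)-2-(acetyloxy)-2-(octa-2,5-diyn-1-yl)-5-oxocyclopent-3-en-1-ylidene]-4-hydroxyhept-5-ynoate | CCC#CCC#CC[C@]1(OC(C)=O)C=CC(=O)/C1=C/C#C[C@@H](CCC(=O)OC)O[Zn]CCC(=O)OC | intermediate
21 | methyl (4R,7E)-4-(acetyloxy)-7-[(2S)-2-(acetyloxy)-2-(octa-2,5-diyn-1-yl)-5-oxocyclopent-3-en-1-ylidene]hept-5-ynoate | CCC#CCC#CC[C@]1(OC(C)=O)C=CC(=O)/C1=C/C#C[C@@H](CCC(=O)OC)OC(C)=O | intermediate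
22 | methyl (4R,5Z,7E)-4-(acetyloxy)-7-[(2S)-2-(acetyloxy)-2-[(2Z,5Z)-octa-2,5-dien-1-yl]-5-oxocyclopent-3-en-1-ylidene]hept-5-enoate | CC/C=C\C/C=C\C[C@]1(OC(C)=O)C=CC(=O)/C1=C/C=C\[C@@H](CCC(=O)OC)OC(C)=O | target

**Totals**
Total step count: 9. Longest linear sequence: 8 steps (steps 2 to 9, from 4 to 22); step 1 supplies 3 for step 6.

**Steps most likely to fail, each with one fallback**

Step 8 (enantioselective homoenolate addition to the polyfunctional ynal). The risks are low ee, sluggish transfer of the chelated β-zincio ester, and attack on the dienone. The fallback sets out from 17 and comes back at 21; it keeps the same C–C bond but takes the stereochemistry out of it. 19 is added to 17 with ClTi(OiPr)3 and no chiral ligand (CH2Cl2, −30 °C) to give the C4-epimeric propargylic alcohol F1. Dess–Martin periodinane/NaHCO3 oxidises this to the ynone F2. Midland reduction with (R)-Alpine-Borane, which reduces alkynyl ketones but leaves the ring dienone alone, gives the (4R)-propargylic alcohol F3. Ac2O/DMAP/pyridine then gives 21.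

Step 9 (global Lindlar reduction of three alkynes beside a cross-conjugated dienone). The risks are over-reduction of the conjugated system and loss of the 5Z geometry. The fallback sets out from 11 and comes back at 22. The two isolated alkynes are reduced early, where nothing else is reducible: H2 over Pd/CaCO3 poisoned with Pb(OAc)2 and quinoline converts 11 into the (Z,Z)-dienyl diol F4. MnO2 gives the dienyl hydroxy-enone F5. The operations of steps 6, 7 and 8 then give in turn the dienyl enyne acetal F6, the dienyl ynal F7 and the 5-yne diacetate F8. The single conjugated alkyne of F8 is finally reduced with Zn dust activated by Cu(OAc)2 and AgNO3 in MeOH/H2O (Boland reduction), which leaves isolated alkenes and the enone alone, to give 22.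

Step 6 (dianion aldol with acetylation and elimination in one flask). The risks are retro-aldol ring opening of the alkoxide before enolisation (which would also racemise C12), incomplete acetylation of the tertiary alkoxide, and a 7E/7Z mixture. The fallback sets out from 12 and comes back at 16. TMSCl/imidazole in DMF gives the tertiary TMS ether F9. One equivalent of LiN(iPr)2 at −78 °C followed by 3 gives, after protonation, the silylated aldol F10. MsCl/Et3N then DBU gives the silylated 7E enyne F11. HF·pyridine in THF gives the free tertiary alcohol F12. Ac2O/DMAP/Et3N acetylates this to 16.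

**Further compounds**
F1 | step 8 | methyl (7E)-7-[(2S)-2-(acetyloxy)-2-(octa-2,5-diyn-1-yl)-5-oxocyclopent-3-en-1-ylidene]-4-hydroxyhept-5-ynoate (both C4 epimers) | CCC#CCC#CC[C@]1(OC(C)=O)C=CC(=O)/C1=C/C#CC(O)CCC(=O)OC
F2 | step 8 | methyl (7E)-7-[(2S)-2-(acetyloxy)-2-(octa-2,5-diyn-1-yl)-5-oxocyclopent-3-en-1-ylidene]-4-oxohept-5-ynoate | CCC#CCC#CC[C@]1(OC(C)=O)C=CC(=O)/C1=C/C#CC(=O)CCC(=O)OC
F3 | step 8 | methyl (4R,7E)-7-[(2S)-2-(acetyloxy)-2-(octa-2,5-diyn-1-yl)-5-oxocyclopent-3-en-1-ylidene]-4-hydroxyhept-5-ynoate | CCC#CCC#CC[C@]1(OC(C)=O)C=CC(=O)/C1=C/C#C[C@@H](CCC(=O)OC)O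
F4 | step 9 | (1R,4S)-1-[(2Z,5Z)-octa-2,5-dien-1-yl]cyclopent-2-ene-1,4-diol | CC/C=C\C/C=C\C[C@]1(O)C=C[C@@H](O)C1
F5 | step 9 | (R)-4-hydroxy-4-[(2Z,5Z)-octa-2,5-dien-1-yl]cyclopent-2-en-1-one | CC/C=C\C/C=C\C[C@]1(O)C=CC(=O)C1
F6 | step 9 | (1S,5E)-5-(4,4-diethoxybut-2-yn-1-ylidene)-1-[(2Z,5Z)-octa-2,5-dien-1-yl]-4-oxocyclopent-2-en-1-yl acetate | CC/C=C\C/C=C\C[C@]1(OC(C)=O)C=CC(=O)/C1=C/C#CC(OCC)OCC
F7 | step 9 | (1S,5E)-1-[(2Z,5Z)-octa-2,5-dien-1-yl]-4-oxo-5-(4-oxobut-2-yn-1-ylidene)cyclopent-2-en-1-yl acetate | CC/C=C\C/C=C\C[C@]1(OC(C)=O)C=CC(=O)/C1=C/C#CC=O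
F8 | step 9 | methyl (4R,7E)-4-(acetyloxy)-7-[(2S)-2-(acetyloxy)-2-[(2Z,5Z)-octa-2,5-dien-1-yl]-5-oxocyclopent-3-en-1-ylidene]hept-5-ynoate | CC/C=C\C/C=C\C[C@]1(OC(C)=O)C=CC(=O)/C1=C/C#C[C@@H](CCC(=O)OC)OC(C)=O
F9 | step 6 | (R)-4-(octa-2,5-diyn-1-yl)-4-[(trimethylsilyl)oxy]cyclopent-2-en-1-one | CCC#CCC#CC[C@]1(O[Si](C)(C)C)C=CC(=O)C1
F10 | step 6 | (4S)-5-(4,4-diethoxy-1-hydroxybut-2-yn-1-yl)-4-(octa-2,5-diyn-1-yl)-4-[(trimethylsilyl)oxy]cyclopent-2-en-1-one (epimers at ring C5 and the side-chain carbinol) | CCC#CCC#CC[C@]1(O[Si](C)(C)C)C=CC(=O)C1C(O)C#CC(OCC)OCC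
F11 | step 6 | (4S,5E)-5-(4,4-diethoxybut-2-yn-1-ylidene)-4-(octa-2,5-diyn-1-yl)-4-[(trimethylsilyl)oxy]cyclopent-2-en-1-one | CCC#CCC#CC[C@]1(O[Si](C)(C)C)C=CC(=O)/C1=C/C#CC(OCC)OCC
F12 | step 6 | (4S,5E)-5-(4,4-diethoxybut-2-yn-1-ylidene)-4-hydroxy-4-(octa-2,5-diyn-1-yl)cyclopent-2-en-1-one | CCC#CCC#CC[C@]1(O)C=CC(=O)/C1=C/C#CC(OCC)OCC
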